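## Analysis of the target

- Compound 15 is a monocyclic γ-butyrolactone; with the ring numbered C1 (carbonyl), C2, C3, C4 (OCH2) and O5, C2 carries a hydroxyl group and, through the benzylic carbon C7, a 4-hydroxy-3-methoxyphenyl ring, while C3 carries a second such ring through the ketone carbon C7'.
- The two adjacent stereocentres are both S: C2 is a fully substituted tertiary alcohol, C3 is a methine next to the aryl ketone, and the aroyl group lies cis to the hydroxyl and trans to the benzyl group.
- C2 cannot epimerise and can only be destroyed by retro-aldol cleavage of C2–C3, whereas C3 epimerises by enolisation and its required configuration should be the more stable one (larger C2 substituent trans, hydroxyl hydrogen-bonded to the ketone), so only C2 needs outside control.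
- The β-hydroxy ketone (O–C2–C3–C7'=O) is open to retro-aldol cleavage and the β-acyloxy ketone (C7'–C3–C4–O5) to elimination, although the latter is slowed because the C4–O5 bond lies in the ring plane, almost orthogonal to an exocyclic enolate at C3.
- The lactone is sensitive to hydroxide and alkoxide, and the two free electron-rich phenols are sensitive to oxidants and to aldehyde electrophiles.
- The hard parts are the absolute configuration of a quaternary carbinol and keeping the two carboxyl groups of the intermediates apart so that the right one becomes the lactone.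
- The strategy rests on reading C1, C2 and C7 with its ring as the carboxyl, keto and benzylic carbons of an arylpyruvic acid, and C3 and C7' as the methyl and keto carbons of pyruvic acid.
- C2–C3 is therefore an aldol bond onto an α-keto acid, C4 is a one-carbon aldehyde unit, and the aroyl ring takes the place of the carboxyl group of pyruvic acid.

## Retrosynthetic reasoning

**15 from 13 (through 14).** Only the two phenol acetates are removed; no skeletal bond is cut. Acetates were chosen because they can be put on in a mildly basic aqueous medium and come off near neutrality, where the lactone and the β-hydroxy ketone survive. The same weakly buffered medium lets C3 settle into its preferred configuration.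

**13 from 10 and 12.** The C7'–aryl bond is cut. Its acyl half is the 2-oxo acid 10, whose carboxyl is lost as the acyl radical forms; its aryl half is the bromide 12. Cutting here means the carboxyl that made 5 an enzyme substrate becomes the leaving group, and no organometallic reagent has to meet a lactone, two esters and a free tertiary alcohol. The forward reaction must form an aryl ketone at room temperature without touching C2 or C3.

**10 from 8 (through 9).** Two bonds are cut, C3–C4 and O5–C1; C4 is a one-carbon aldehyde electrophile. C3 is the α-carbon of a 2-oxo acid and so enolises under mild conditions. The isopropylidene ketal of 8 settles three points at once. The tertiary oxygen is blocked, so it can neither start a retro-aldol nor close onto the oxo-acid carboxyl. C1 is an activated ester, while the oxo-acid carboxyl is an inert carboxylate under base. The new hydroxymethyl group of 9 can therefore only acylate on C1, which gives the wanted lactone and frees the tertiary hydroxyl in the same event. A free diacid would leave this regiochemistry open, since 4-hydroxy-2-oxo acids usually lactonise on the oxo-acid carboxyl.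

**8 from 7 from 6.** These are protecting-group operations only: the phenol is acetylated on the dicarboxylate in aqueous medium, then the α-hydroxy acid is ketalised. Neither touches C2.

**6 from 4 and 5.** The C2–C3 bond is cut. This is the one disconnection that creates the quaternary stereocentre, and it splits the carbon skeleton into two achiral keto acids. The forward reaction must add the enolate of 5 to one face of the keto form of 4, without self-condensation of the largely enolised 4. An enzyme active site can do that; a small base cannot.

**4 from 3 from 1 and 2.** The benzylic C7–C2 framework comes from azlactone condensation of the aldehyde 1 with the glycine derivative 2 and hydrolysis of 3. This is a two-step classical route that needs no protecting group.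

**12 from 11.** Acetylation of the phenol, so that the aryl bromide carries the same protecting group as 10.

## Alternatives that were turned down

**Alternative 1:** The C3–C4 bond is traced back to a seven-membered methylene acylal A1, in which C4 sits between the acyl oxygen O5 and the enol-ether oxygen of the aryl ketone.
- Forward key step: a silyl triflate or alkylaluminium chloride Lewis acid ionises the C4–O(enol) bond. The acyloxy-stabilised oxocarbenium ion and the ketone enolate recombine through C3, contracting the ring to the silyl-protected lactone A2 (a Petasis–Ferrier-type rearrangement).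
- For: C4 is already attached to O5, so there is no question which carboxyl ends up in the lactone, and the C3–C4 bond forms intramolecularly. On this point it is stronger than the chosen route, which needs the dioxolanone device of 8 for the same certainty.
- Against: the step does not create C2. A1 must already be enantiopure at its silyloxy carbon, so the real stereochemical problem moves to an earlier, separate asymmetric step. A1 itself needs O-alkylation of a ketone enolate within a medium ring. The closure is endo with respect to the oxocarbenium ion. A trimethylsilyl ether has to survive a silyl triflate. The benzyl ethers must later be hydrogenolysed next to an aryl ketone.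
- Comparison: the chosen route sets C2 catalytically from two achiral acids in its third step; Alternative 1 offers nothing comparable for C2.

**Alternative 2:** The C2–C7 bond is cut. The precursor is the 2-hydroxyfuran-3(2H)-one A3.
- Forward key step: an α-ketol shift under a chiral divalent copper bis(oxazoline) Lewis acid. The hemiketal carbon becomes the lactone carbonyl, and the benzyl group migrates to the neighbouring ketone carbon, giving the unsaturated lactone A4.
- For: it makes the tertiary carbinol by asymmetric catalysis, with both aryl groups and the lactone already in place. One hydrogenation could then saturate C3=C4 and remove the benzyl ethers. After its key step it is shorter than the chosen route.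
- Against: A3 is a vinylogous ester, and the shift trades it for an enol-ester lactone. The driving force is doubtful and α-ketol shifts are reversible. The catalyst must select between rapidly interconverting hemiketal enantiomers. C3 is still sp2 afterwards, so its configuration and the chemoselective reduction next to an aryl ketone remain open.
- Comparison: the chosen route has an equilibrium too, but it can be pushed with an excess of 5, and its acceptor class is known for the enzyme family.

**Alternative 3:** O5–C4 and C2–C3 are cut together. The partners are the aryl vinyl ketone A5 and the O-benzyl arylpyruvic acid A6.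
- Forward key step: under a bifunctional tertiary amine–thiourea catalyst the carboxylate adds to the enone terminus, and the resulting β-acyloxy ketone closes by aldol addition of C3 to the tethered ketone, giving A7.
- For: it is the most convergent plan. Skeleton, ring and both stereocentres come in one step, with only debenzylation left. In step count it clearly beats the chosen route.
- Against: A6 is largely enolised in organic solvents, and its enol is a carbon nucleophile at C7, so C-addition to A5 competes with the slow, reversible O-addition of a carboxylate. The enantio-determining event is a reversible ketone aldol under hydrogen-bond control. A5 polymerises easily.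
- Comparison: the chosen route gives up this brevity. In return the active site imposes the keto form of the acceptor and fixes the face of attack, so the risk is limited to one precedented enzymatic step.

Key step: step 3

Assumption: an (S)-selective member of the aldolase family that accepts 4 is available (both enantiopreferences occur in the family), and 6 is handled only as its dicarboxylate salt, in which form it neither lactonises nor reverts quickly.

## Route

Step 1
Reactants: 1 vanillin + 2 N-acetylglycine
Product: 3 (Z)-4-(4-acetoxy-3-methoxybenzylidene)-2-methyloxazol-5(4H)-one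
Conditions: Ac2O, NaOAc, 100 °C
Reagents that add atoms: acetic anhydride, CC(=O)OC(C)=O
Why: Erlenmeyer–Plöchl azlactone synthesis: the anhydride cyclodehydrates the acylglycine, the active methylene of the oxazolone condenses with the aldehyde, and the phenol is acetylated on the way; the more stable (Z)-alkene should result.

Step 2
Reactants: 3 (Z)-4-(4-acetoxy-3-methoxybenzylidene)-2-methyloxazol-5(4H)-one
Product: 4 3-(4-hydroxy-3-methoxyphenyl)-2-oxopropanoic acid
Conditions: 3 M aq. HCl, reflux, N2; crystallisation on cooling
Reagents that add atoms: water, O
Why: Acid hydrolysis opens the azlactone, cleaves the enamide to the 2-oxo acid and removes the aryl acetate, the classical route to arylpyruvic acids; no stereocentre is involved.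

Step 3
Reactants: 4 3-(4-hydroxy-3-methoxyphenyl)-2-oxopropanoic acid + 5 pyruvic acid
Product: 6 (S)-4-hydroxy-4-(4-hydroxy-3-methoxybenzyl)-2-oxopentanedioic acid (isolated as the disodium salt)
Conditions: NaHCO3 (to pH 7.5, both acids as sodium salts; pyruvic acid in fivefold excess; CO2 purged with N2), (S)-selective 4-hydroxy-4-methyl-2-oxoglutarate (HMG/CHA-type) pyruvate aldolase, MgCl2 (2 mM), HEPES buffer pH 7.5, 25 °C, N2; ultrafiltration, anion-exchange chromatography, lyophilisation
Reagents that add atoms: none
Why: Pyruvate binds through its carboxylate and keto oxygens to the active-site magnesium dication and is deprotonated at the methyl group, and the metal-bound enolate adds through C3 to the keto carbon C2 of 4, which is held by its own carboxylate so that one face is exposed. The closest known reaction type is the addition of pyruvate to indol-3-ylpyruvic and phenylpyruvic acid by this aldolase family, the reverse of its natural cleavage of 4-substituted 4-hydroxy-2-oxoglutarates. No ring closes; one skeletal bond (C2–C3) and one stereocentre are formed. The configuration of the new tertiary carbinol C2 is set by the enzyme alone, and the (S)-selective member is used. The step needs enantioface selectivity at the ketone, 4 acting only as acceptor, and a workable equilibrium position. Two-point binding of the keto acid secures the first, the small donor site that takes only the enolate of 5 secures the second, and the excess of 5 the third. Self-addition of 5 is reversible, consumes only the cheap partner, and its product should separate on the ion exchanger. Neutralisation with hydrogencarbonate avoids any local excess of strong base, and water at pH 7.5 supplies 4 in its keto form with the phenol unprotected, which a small base in an organic solvent would not do.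

Step 4
Reactants: 6 (S)-4-hydroxy-4-(4-hydroxy-3-methoxybenzyl)-2-oxopentanedioic acid (disodium salt)
Product: 7 (S)-4-(4-acetoxy-3-methoxybenzyl)-4-hydroxy-2-oxopentanedioic acid
Conditions: Ac2O, NaHCO3, H2O, 0 °C; then cold aq. HCl to pH 2, NaCl, EtOAc/THF extraction, used at once
Reagents that add atoms: acetic anhydride, CC(=O)OC(C)=O
Why: Schotten–Baumann-type acetylation: at pH about 8 only the phenoxide is acylated at a useful rate, the tertiary alcohol is inert and mixed anhydrides of the carboxylates hydrolyse back. As a dicarboxylate the aldol adduct stays open-chain and is not exposed to strong base.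

Step 5
Reactants: 7 (S)-4-(4-acetoxy-3-methoxybenzyl)-4-hydroxy-2-oxopentanedioic acid
Product: 8 3-[(4S)-4-(4-acetoxy-3-methoxybenzyl)-2,2-dimethyl-5-oxo-1,3-dioxolan-4-yl]-2-oxopropanoic acid
Conditions: 2-methoxypropene (3 equiv), PPTS (cat.), CH2Cl2/THF, 0 °C → rt; brief aqueous wash at pH 3
Reagents that add atoms: 2-methoxypropene, COC(C)=C
Why: Acid-catalysed acetonide (1,3-dioxolan-4-one) formation of an α-hydroxy acid: the oxocarbenium ion from the enol ether is trapped by the tertiary hydroxyl and its own carboxyl in a five-membered ring, as with malic and citramalic acid, whose second carboxyl stays free. Cation capture should outrun any acyl substitution at the oxo-acid carboxyl, the labile mixed ketal ester of that carboxyl falls apart in the wash, and C2 is not touched.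

Step 6
Reactants: 8 3-[(4S)-4-(4-acetoxy-3-methoxybenzyl)-2,2-dimethyl-5-oxo-1,3-dioxolan-4-yl]-2-oxopropanoic acid
Product: 10 2-[(3S,4S)-4-(4-acetoxy-3-methoxybenzyl)-4-hydroxy-5-oxotetrahydrofuran-3-yl]-2-oxoacetic acid, via hydroxymethyl dioxolanone keto acid 9 (not isolated)
Conditions: CH2O (ca. 1 M in THF, 1.3 equiv), MgBr2·OEt2 (1.1 equiv), Et3N (2.5 equiv), THF, −20 °C → rt; cold aq. citric acid, EtOAc
Reagents that add atoms: formaldehyde, C=O
Why: Soft enolisation of the 2-oxo carboxylate, chelated to magnesium as in the aldolase, and aldol addition to formaldehyde form C3–C4 (the classical hydroxymethylation of 2-oxo acids). The new alkoxide of 9 then attacks the only acyl donor present, the dioxolanone carbonyl C1 (5-exo-trig), expelling acetone and freeing the tertiary hydroxyl, so the lactone regiochemistry is fixed by structure. C3 stays epimerisable under the amine and should settle with the oxalyl group trans to the benzyl group; a second addition would have to build a quaternary C3 next to quaternary C2.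

Step 7
Reactants: 11 4-bromo-2-methoxyphenol
Product: 12 4-bromo-2-methoxyphenyl acetate
Conditions: Ac2O, pyridine, DMAP (cat.), CH2Cl2, rt
Reagents that add atoms: acetic anhydride, CC(=O)OC(C)=O
Why: Standard nucleophile-catalysed acetylation of a phenol; the acetate also makes the bromide less electron-rich for oxidative addition.

Step 8
Reactants: 10 2-[(3S,4S)-4-(4-acetoxy-3-methoxybenzyl)-4-hydroxy-5-oxotetrahydrofuran-3-yl]-2-oxoacetic acid + 12 4-bromo-2-methoxyphenyl acetate
Product: 13 (3S,4S)-4-(4-acetoxy-3-methoxybenzoyl)-3-(4-acetoxy-3-methoxybenzyl)-3-hydroxydihydrofuran-2(3H)-one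
Conditions: Ir[dF(CF3)ppy]2(dtbbpy)PF6 (2 mol %), NiCl2·glyme (10 mol %), 4,4'-di-tert-butyl-2,2'-bipyridine (15 mol %), Li2CO3, H2O (2 equiv), aryl bromide in 1.5-fold amount, DMF, blue LEDs, rt, degassed
Reagents that add atoms: none
Why: Nickel/photoredox decarboxylative acyl–aryl coupling of a 2-oxo acid: the excited trivalent iridium photocatalyst oxidises the carboxylate, loss of CO2 gives the acyl radical at C7', and the arylnickel species from oxidative addition of 12 to zerovalent nickel captures it and forms the ketone by reductive elimination. Secondary alkyl 2-oxo acids are known substrates. The σ-type acyl radical leaves C3 alone, and C2, the lactone and the tertiary alcohol take no part.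

Step 9
Reactants: 13 (3S,4S)-4-(4-acetoxy-3-methoxybenzoyl)-3-(4-acetoxy-3-methoxybenzyl)-3-hydroxydihydrofuran-2(3H)-one
Product: 15 (3S,4S)-3-hydroxy-3-(4-hydroxy-3-methoxybenzyl)-4-(4-hydroxy-3-methoxybenzoyl)dihydrofuran-2(3H)-one, via benzyl-ring monoacetate 14 (not isolated)
Conditions: NH4OAc (excess), MeOH/H2O 4:1, rt → 40 °C until the C3 epimer composition no longer changes
Reagents that add atoms: none
Why: Near-neutral ammonium acetate-mediated hydrolysis of aryl acetates, the one para to the ketone first, leaves the alkyl lactone and the β-hydroxy ketone alone. The same buffer allows enolisation at C3, which should equilibrate towards the epimer with the aroyl group trans to the benzyl group and hydrogen-bonded to the hydroxyl, which is the target.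

## Compound list

1 | vanillin | COc1cc(C=O)ccc1O | starting material
2 | N-acetylglycine | CC(=O)NCC(=O)O | starting material
3 | (Z)-4-(4-acetoxy-3-methoxybenzylidene)-2-methyloxazol-5(4H)-one | COc1cc(/C=C2\N=C(C)OC2=O)ccc1OC(C)=O | intermediate
4 | 3-(4-hydroxy-3-methoxyphenyl)-2-oxopropanoic acid | COc1cc(CC(=O)C(=O)O)ccc1O | intermediate
5 | pyruvic acid | CC(=O)C(=O)O | starting material
6 | (S)-4-hydroxy-4-(4-hydroxy-3-methoxybenzyl)-2-oxopentanedioic acid | COc1cc(C[C@@](CC(=O)C(=O)O)(O)C(=O)O)ccc1O | intermediate
7 | (S)-4-(4-acetoxy-3-methoxybenzyl)-4-hydroxy-2-oxopentanedioic acid | COc1cc(C[C@@](CC(=O)C(=O)O)(O)C(=O)O)ccc1OC(C)=O | intermediate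
8 | 3-[(4S)-4-(4-acetoxy-3-methoxybenzyl)-2,2-dimethyl-5-oxo-1,3-dioxolan-4-yl]-2-oxopropanoic acid | COc1cc(C[C@@]2(CC(=O)C(=O)O)OC(C)(C)OC2=O)ccc1OC(C)=O | intermediate
9 | 3-[(4S)-4-(4-acetoxy-3-methoxybenzyl)-2,2-dimethyl-5-oxo-1,3-dioxolan-4-yl]-4-hydroxy-2-oxobutanoic acid (both C3 epimers) | COc1cc(C[C@@]2(C(CO)C(=O)C(=O)O)OC(C)(C)OC2=O)ccc1OC(C)=O | intermediate
10 | 2-[(3S,4S)-4-(4-acetoxy-3-methoxybenzyl)-4-hydroxy-5-oxotetrahydrofuran-3-yl]-2-oxoacetic acid | COc1cc(C[C@@]2(O)C(=O)OC[C@@H]2C(=O)C(=O)O)ccc1OC(C)=O | intermediate
11 | 4-bromo-2-methoxyphenol | COc1cc(Br)ccc1O | starting material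
12 | 4-bromo-2-methoxyphenyl acetate | COc1cc(Br)ccc1OC(C)=O | intermediate
13 | (3S,4S)-4-(4-acetoxy-3-methoxybenzoyl)-3-(4-acetoxy-3-methoxybenzyl)-3-hydroxydihydrofuran-2(3H)-one | COc1cc(C[C@@]2(O)C(=O)OC[C@@H]2C(=O)c2ccc(OC(C)=O)c(OC)c2)ccc1OC(C)=O | intermediate
14 | (3S,4S)-3-(4-acetoxy-3-methoxybenzyl)-3-hydroxy-4-(4-hydroxy-3-methoxybenzoyl)dihydrofuran-2(3H)-one | COc1cc(C[C@@]2(O)C(=O)OC[C@@H]2C(=O)c2ccc(O)c(OC)c2)ccc1OC(C)=O | intermediate
15 | (3S,4S)-3-hydroxy-3-(4-hydroxy-3-methoxybenzyl)-4-(4-hydroxy-3-methoxybenzoyl)dihydrofuran-2(3H)-one | COc1cc(C[C@@]2(O)C(=O)OC[C@@H]2C(=O)c2ccc(O)c(OC)c2)ccc1O | target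

## Step count and least certain steps

Total step count: 9. Longest linear sequence: 8 steps (steps 1–6, 8 and 9, from vanillin); step 7 is a one-step branch.

**Step 3 (key step).** What may go wrong:
- poor acceptance of the methoxy-substituted keto acid, or an equilibrium that stops at low conversion;
- consumption of 5 by self-addition;
- insufficient facial selectivity of the enzyme chosen;
- erosion of enantiopurity by non-enzymatic retro-aldol and re-addition during isolation.

Fallback, setting out from 4 and 5: a hydroxide-mediated cross-aldol addition in water (KOH, pH 12–13, 0–5 °C, excess of 5 as its potassium salt) should give racemic 4-hydroxy-4-(4-hydroxy-3-methoxybenzyl)-2-oxopentanedioic acid F1. Acetylation as in step 4 would give racemic 4-(4-acetoxy-3-methoxybenzyl)-4-hydroxy-2-oxopentanedioic acid F2. Ketalisation as in step 5 would then give racemic 3-[4-(4-acetoxy-3-methoxybenzyl)-2,2-dimethyl-5-oxo-1,3-dioxolan-4-yl]-2-oxopropanoic acid F3, an organic-soluble mono-acid. Its enantiomers would be separated by preparative chromatography on a chiral stationary phase; the (S)-enantiomer is 8, where the route is rejoined.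

**Step 5.** What may go wrong: ring closure of the tertiary hydroxyl onto the oxo-acid carboxyl (enol lactone formation) before or instead of ketalisation, and esterification of the oxo acid, either of which removes the handle for step 6.

Fallback, setting out from 6: classical aqueous hydroxymethylation of the dicarboxylate (aq. CH2O, K2CO3 buffer, pH about 9.5, 0 °C → rt, kept short so that hydroxymethylation of the phenol ring stays slow) should give (4S)-4-hydroxy-4-(4-hydroxy-3-methoxybenzyl)-3-(hydroxymethyl)-2-oxopentanedioic acid F4. Acidification to pH 1–2 lactonises it without regiocontrol, and the lactone isomers are then sorted by a short stay at pH 7: lactone links on the oxo-acid carboxyl are activated α-keto esters and reopen there, while the α-hydroxy γ-lactone survives, and the reopened material is recycled. This gives 2-[(3S,4S)-4-hydroxy-4-(4-hydroxy-3-methoxybenzyl)-5-oxotetrahydrofuran-3-yl]-2-oxoacetic acid F5, which is acetylated at the phenol (Ac2O, aq. NaHCO3, 0 °C) to rejoin the route at 10.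

**Step 6.** What may go wrong:
- slow enolisation of the hindered carboxylate;
- a second hydroxymethylation;
- O-acylation of the enolate by the dioxolanone;
- cleavage of the dioxolanone by adventitious water, which loses the differentiation of the carboxyls;
- retro-aldol cleavage once the tertiary hydroxyl is set free.

Fallback, setting out from 8, with the order of events changed: arylation of 8 with 12 under the conditions of step 8 should give (5S)-5-(4-acetoxy-3-methoxybenzyl)-5-[2-(4-acetoxy-3-methoxyphenyl)-2-oxoethyl]-2,2-dimethyl-1,3-dioxolan-4-one F6. TMSOTf and Et3N in CH2Cl2 at 0 °C would convert it to the silyl enol ether (5S)-5-(4-acetoxy-3-methoxybenzyl)-5-[(Z)-2-(4-acetoxy-3-methoxyphenyl)-2-(trimethylsilyloxy)vinyl]-2,2-dimethyl-1,3-dioxolan-4-one F7. A Mukaiyama-type hydroxymethylation (aq. CH2O, Yb(OTf)3 cat., THF/H2O, rt) would give (5S)-5-(4-acetoxy-3-methoxybenzyl)-5-[1-(4-acetoxy-3-methoxyphenyl)-3-hydroxy-1-oxopropan-2-yl]-2,2-dimethyl-1,3-dioxolan-4-one F8, whose hydroxyl closes onto the dioxolanone with loss of acetone (Et3N cat.) to rejoin the route at 13. Only one acyl group is left at that stage, so even if the ketal hydrolyses, the single carboxyl can only give the wanted lactone.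

**Step 8.** What may go wrong:
- decarbonylation of the secondary acyl radical before nickel captures it;
- reduction of the acyl radical to the aldehyde;
- slow oxidative addition of the electron-rich bromide;
- partial loss of the aryl acetates to carbonate, after which the free phenol quenches the photocatalyst.

Fallback, setting out from 10: oxidative decarboxylation with aq. H2O2 (THF/H2O, pH 5–6, 0 °C) should give (3S,4S)-4-(4-acetoxy-3-methoxybenzyl)-4-hydroxy-5-oxotetrahydrofuran-3-carboxylic acid F9. Benzenethiol, EDC·HCl and DMAP (cat.) in CH2Cl2 would give S-phenyl (3S,4S)-4-(4-acetoxy-3-methoxybenzyl)-4-hydroxy-5-oxotetrahydrofuran-3-carbothioate F10. A Liebeskind–Srogl coupling with purchased (4-hydroxy-3-methoxyphenyl)boronic acid (Pd2(dba)3, tri(2-furyl)phosphine, Cu(O2CC4H3S), the monovalent copper thiophene-2-carboxylate, THF, 50 °C) runs base-free and tolerates the free phenol. It should give the monoacetate 14 directly, where the route is rejoined within step 9.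

## Further compounds

F1 | step 3 | rac-4-hydroxy-4-(4-hydroxy-3-methoxybenzyl)-2-oxopentanedioic acid | COc1cc(CC(CC(=O)C(=O)O)(O)C(=O)O)ccc1O
F2 | step 3 | rac-4-(4-acetoxy-3-methoxybenzyl)-4-hydroxy-2-oxopentanedioic acid | COc1cc(CC(CC(=O)C(=O)O)(O)C(=O)O)ccc1OC(C)=O
F3 | step 3 | rac-3-[4-(4-acetoxy-3-methoxybenzyl)-2,2-dimethyl-5-oxo-1,3-dioxolan-4-yl]-2-oxopropanoic acid | COc1cc(CC2(CC(=O)C(=O)O)OC(C)(C)OC2=O)ccc1OC(C)=O
F4 | step 5 | (4S)-4-hydroxy-4-(4-hydroxy-3-methoxybenzyl)-3-(hydroxymethyl)-2-oxopentanedioic acid (both C3 epimers) | COc1cc(C[C@@](C(CO)C(=O)C(=O)O)(O)C(=O)O)ccc1O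
F5 | step 5 | 2-[(3S,4S)-4-hydroxy-4-(4-hydroxy-3-methoxybenzyl)-5-oxotetrahydrofuran-3-yl]-2-oxoacetic acid | COc1cc(C[C@@]2(O)C(=O)OC[C@@H]2C(=O)C(=O)O)ccc1O
F6 | step 6 | (5S)-5-(4-acetoxy-3-methoxybenzyl)-5-[2-(4-acetoxy-3-methoxyphenyl)-2-oxoethyl]-2,2-dimethyl-1,3-dioxolan-4-one | COc1cc(C[C@@]2(CC(=O)c3ccc(OC(C)=O)c(OC)c3)OC(C)(C)OC2=O)ccc1OC(C)=O
F7 | step 6 | (5S)-5-(4-acetoxy-3-methoxybenzyl)-5-[(Z)-2-(4-acetoxy-3-methoxyphenyl)-2-(trimethylsilyloxy)vinyl]-2,2-dimethyl-1,3-dioxolan-4-one | COc1cc(C[C@@]2(/C=C(\O[Si](C)(C)C)c3ccc(OC(C)=O)c(OC)c3)OC(C)(C)OC2=O)ccc1OC(C)=O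
F8 | step 6 | (5S)-5-(4-acetoxy-3-methoxybenzyl)-5-[1-(4-acetoxy-3-methoxyphenyl)-3-hydroxy-1-oxopropan-2-yl]-2,2-dimethyl-1,3-dioxolan-4-one (both epimers at the new methine) | COc1cc(C[C@@]2(C(CO)C(=O)c3ccc(OC(C)=O)c(OC)c3)OC(C)(C)OC2=O)ccc1OC(C)=O
F9 | step 8 | (3S,4S)-4-(4-acetoxy-3-methoxybenzyl)-4-hydroxy-5-oxotetrahydrofuran-3-carboxylic acid | COc1cc(C[C@@]2(O)C(=O)OC[C@@H]2C(=O)O)ccc1OC(C)=O
F10 | step 8 | S-phenyl (3S,4S)-4-(4-acetoxy-3-methoxybenzyl)-4-hydroxy-5-oxotetrahydrofuran-3-carbothioate | COc1cc(C[C@@]2(O)C(=O)OC[C@@H]2C(=O)Sc2ccccc2)ccc1OC(C)=O
A1 | alternative 1 | (5S)-5-[4-(benzyloxy)-3-methoxybenzyl]-7-[4-(benzyloxy)-3-methoxyphenyl]-5-(trimethylsilyloxy)-1,3-dioxepin-4(5H)-one | COc1cc(C[C@]2(O[Si](C)(C)C)C=C(c3ccc(OCc4ccccc4)c(OC)c3)OCOC2=O)ccc1OCc1ccccc1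
A2 | alternative 1 | (3S,4S)-4-[4-(benzyloxy)-3-methoxybenzoyl]-3-[4-(benzyloxy)-3-methoxybenzyl]-3-(trimethylsilyloxy)dihydrofuran-2(3H)-one | COc1cc(C[C@@]2(O[Si](C)(C)C)C(=O)OC[C@@H]2C(=O)c2ccc(OCc3ccccc3)c(OC)c2)ccc1OCc1ccccc1
A3 | alternative 2 | 2-[4-(benzyloxy)-3-methoxybenzyl]-4-[4-(benzyloxy)-3-methoxybenzoyl]-2-hydroxyfuran-3(2H)-one (racemic) | COc1cc(CC2(O)OC=C(C(=O)c3ccc(OCc4ccccc4)c(OC)c3)C2=O)ccc1OCc1ccccc1
A4 | alternative 2 | (S)-4-[4-(benzyloxy)-3-methoxybenzoyl]-3-[4-(benzyloxy)-3-methoxybenzyl]-3-hydroxyfuran-2(3H)-one | COc1cc(C[C@@]2(O)C(=O)OC=C2C(=O)c2ccc(OCc3ccccc3)c(OC)c2)ccc1OCc1ccccc1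
A5 | alternative 3 | 1-[4-(benzyloxy)-3-methoxyphenyl]prop-2-en-1-one | C=CC(=O)c1ccc(OCc2ccccc2)c(OC)c1
A6 | alternative 3 | 3-[4-(benzyloxy)-3-methoxyphenyl]-2-oxopropanoic acid | COc1cc(CC(=O)C(=O)O)ccc1OCc1ccccc1
A7 | alternative 3 | (3S,4S)-4-[4-(benzyloxy)-3-methoxybenzoyl]-3-[4-(benzyloxy)-3-methoxybenzyl]-3-hydroxydihydrofuran-2(3H)-one | COc1cc(C[C@@]2(O)C(=O)OC[C@@H]2C(=O)c2ccc(OCc3ccccc3)c(OC)c2)ccc1OCc1ccccc1
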